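**Retrosynthetic overview**
1. Lactol **18** ⇐ DIBAL reduction of acetoxy-lactone **17** ⇐ acetylation of alcohol **16**, whose C–OH stereocentre comes from CBS reduction of ring enone **15**.
2. The δ-lactone and the exocyclic (E)-dienyl group of **15** ⇐ 6-exo-dig radical lactonisation of iodomethyl ester **14** onto the conjugated enyne. This is the last ring formed.
3. Key step, and the first ring formed: the nine-membered ring of **12** ⇐ 9-exo-dig radical macrocyclisation of the α-ester radical from **11** onto a terminal alkyne. This forms the C–C bond and the exocyclic methylene together. The ring enone makes the chain trisubstituted alkene polarity-mismatched, so it does not intercept the radical.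
4. **11** ⇐ cross-metathesis of **6** with hex-1-en-5-yn-3-ol, then oxidation. **6** ⇐ Cu-catalysed asymmetric conjugate addition–iodination of dienynoate **4**, which comes from **1** and **3**.

Assumptions: the ligand and catalyst enantiomers in Steps 3 and 11 are the ones giving the configurations drawn. The lactol equilibrates among anomers, and the drawn anomer is taken as the one isolated.

---

**Step 1**
Reactants: **1** 2-methylbut-3-yn-2-ol
Product: **2** (E)-4-iodo-2-methylbut-3-en-2-ol
Conditions: Cp2Zr(H)Cl (2.2 equiv), THF, rt, 1 h; then I2 (1.3 equiv), 0 °C
Reagents that add atoms: iodine, II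
Why: Hydrozirconation is syn and anti-Markovnikov, and iododezirconation with retention gives the (E)-vinyl iodide (Schwartz hydrozirconation/iodination).

**Step 2**
Reactants: **3** methyl (E)-pent-2-en-4-ynoate; **2**
Product: **4** methyl (2E,6E)-8-hydroxy-8-methylnona-2,6-dien-4-ynoate
Conditions: Pd(PPh3)2Cl2 (3 mol%), CuI (6 mol%), Et3N, THF, 0 °C → rt
Reagents that add atoms: none
Why: Sonogashira coupling of the terminal alkyne with the vinyl iodide retains both alkene geometries and assembles the C1–C8 carbon skeleton (ester carbon through the CMe2OH carbon) in one step.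

**Step 3**
Reactants: **4**; **5** 4-bromo-2-methylbut-1-ene (converted in situ to its Grignard reagent with Mg)
Product: **6** methyl (3R,6E)-8-hydroxy-2-iodo-8-methyl-3-(3-methylbut-3-en-1-yl)non-6-en-4-ynoate (mixture of C2 epimers)
Conditions: **5** + Mg, THF, then 3-methylbut-3-enyl-MgBr (2.3 equiv), CuBr·SMe2 (5 mol%), Josiphos ligand (6 mol%, enantiomer chosen to give 3R), tBuOMe, –78 °C, 16 h; then I2 (1.5 equiv), –78 °C
Reagents that add atoms: iodine, II
Why: Proposed new method: the chiral Cu–alkyl adds 1,4 to the enoate β-carbon of the dienynoate, which sets the C3 stereocentre, and the resulting magnesium enolate is iodinated in the same pot. The closest known reaction is Cu/Josiphos asymmetric conjugate addition of Grignard reagents to α,β-unsaturated esters with enolate trapping. The C2 centre is erased later in the radical step.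

**Step 4**
Reactants: **7** acrolein; **8** propargyl bromide
Product: **9** (±)-hex-1-en-5-yn-3-ol
Conditions: Zn dust, THF/sat. aq. NH4Cl, 0 °C → rt
Reagents that add atoms: none
Why: Zinc Barbier propargylation of the aldehyde gives the homopropargylic alcohol, racemic because the carbinol stereocentre is destroyed in Step 6.

**Step 5**
Reactants: **6**; **9** (4 equiv)
Product: **10** methyl (3R,6E)-8-hydroxy-3-[(3E)-5-hydroxy-3-methyloct-3-en-7-yn-1-yl]-2-iodo-8-methylnon-6-en-4-ynoate (epimeric at C2 and the carbinol)
Conditions: Hoveyda–Grubbs II (5 mol%), CH2Cl2, 40 °C, 14 h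
Reagents that add atoms: none
Why: Cross-metathesis of the 1,1-disubstituted alkene with the vinyl carbinol forms the trisubstituted alkene, which is E because the chain prefers the trans arrangement, and releases ethylene.

**Step 6**
Reactants: **10**
Product: **11** methyl (3R,6E)-8-hydroxy-2-iodo-8-methyl-3-[(3E)-3-methyl-5-oxooct-3-en-7-yn-1-yl]non-6-en-4-ynoate
Conditions: Dess–Martin periodinane (1.5 equiv), NaHCO3, CH2Cl2, 0 °C → rt
Reagents that add atoms: none
Why: Chemoselective oxidation of the secondary allylic alcohol to the enone (Dess–Martin oxidation) removes the carbinol stereocentre and deactivates the chain alkene toward the electrophilic radical of Step 7.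

**Step 7 (key step)**
Reactants: **11**
Product: **12** methyl (5E)-9-[(3E)-5-hydroxy-5-methylhex-3-en-1-yn-1-yl]-6-methyl-2-methylidene-4-oxocyclonon-5-ene-1-carboxylate (ester and alkynyl groups trans, absolute configuration as in the SMILES)
Conditions: Bu3SnH (1.5 equiv, syringe pump over 12 h), AIBN (0.3 equiv), benzene (2 mM), 80 °C
Reagents that add atoms: none (only H is added)
Why: Proposed new method: Bu3Sn• abstracts I to give the α-ester radical, which closes 9-exo-dig onto the internal carbon of the terminal alkyne. The resulting exocyclic vinyl radical abstracts H to give the =CH2 group. The new centre at C1 is set trans to the C9 alkynyl group by minimal transannular strain, and the enone polarity-mismatches any 5-exo/6-endo attack on the chain alkene. The closest known reaction is a stannane-mediated macrocyclisation of an α-halo ester radical onto an alkyne.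

**Step 8**
Reactants: **12**
Product: **13** the corresponding carboxylic acid
Conditions: Me3SnOH (5 equiv), 1,2-DCE, 60 °C, 12 h
Reagents that add atoms: trimethyltin hydroxide, C[Sn](C)(C)O
Why: Mild Me3SnOH ester cleavage avoids isomerising the acidic, allylic C1–H or the exocyclic alkene and touches neither the enone nor the tertiary alcohol.

**Step 9**
Reactants: **13**
Product: **14** the iodomethyl ester of **13**
Conditions: CH2I2 (10 equiv), NaHCO3 (3 equiv), DMF, 25 °C, 24 h
Reagents that add atoms: diiodomethane, ICI
Why: Carboxylate SN2 on CH2I2 gives the iodomethyl ester, which is the radical precursor for the lactone ring.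

**Step 10**
Reactants: **14**
Product: **15** trans-fused nine/six lactone: 3-methylidene, 5-oxo, E-ring-alkene macrocycle with the (E)-4-hydroxy-4-methylpent-2-en-1-ylidene group on the lactone ring; C–CO is R and C–alkylidene is S, as in the SMILES
Conditions: Bu3SnH (1.3 equiv, syringe pump over 10 h), AIBN (0.2 equiv), benzene (3 mM), 80 °C
Reagents that add atoms: none (only H is added)
Why: Proposed new method: the α-acyloxymethyl radical closes 6-exo-dig onto the alkyne carbon attached to the ring, forming the δ-lactone and the conjugated dienyl vinyl radical. This radical then takes H from the side anti to the bulky nine-membered-ring carbon, which places the dienyl chain cis to that ring carbon (the E-exocyclic alkene of the target). The existing C1/C9 trans relationship becomes the trans ring fusion. The closest known reaction is 6-exo-dig radical cyclisation onto enynes (Stork-type) with kinetic H-transfer.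

**Step 11**
Reactants: **15**
Product: **16** allylic alcohol (ring C–OH is R)
Conditions: (S)-Me-CBS (20 mol%), catecholborane (1.5 equiv), toluene, –78 °C
Reagents that add atoms: none (only H is added)
Why: Catalyst-controlled 1,2-reduction of the enone (Corey–Bakshi–Shibata) sets the C–OH stereocentre; the lactone, exocyclic alkenes and tertiary alcohol are untouched.

**Step 12**
Reactants: **16**
Product: **17** acetoxy-lactone
Conditions: Ac2O (3 equiv), DMAP (0.1 equiv), Et3N, CH2Cl2, 0 °C, 1 h
Reagents that add atoms: acetic anhydride, CC(=O)OC(C)=O
Why: The secondary allylic alcohol is acetylated selectively over the hindered tertiary alcohol, and the stereocentre is retained.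

**Step 13**
Reactants: **17**
Product: **18** Asterolaurin D
Conditions: DIBAL-H (2.3 equiv), CH2Cl2, –78 °C, 30 min; Rochelle salt work-up
Reagents that add atoms: none (only H is added)
Why: Low-temperature DIBAL reduces the strained δ-lactone to the lactol faster than the acetate (one equivalent goes to the free tertiary OH), and the anomeric centre equilibrates to the natural anomer.

---

**Compound list**

| # | Name | SMILES | Role |
|---|---|---|---|
| 1 | 2-methylbut-3-yn-2-ol | CC(C)(O)C#C | starting material |
| 2 | (E)-4-iodo-2-methylbut-3-en-2-ol | CC(C)(O)/C=C/I | intermediate |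
| 3 | methyl (E)-pent-2-en-4-ynoate | COC(=O)/C=C/C#C | starting material |
| 4 | methyl (2E,6E)-8-hydroxy-8-methylnona-2,6-dien-4-ynoate | COC(=O)/C=C/C#C/C=C/C(C)(C)O | intermediate |
| 5 | 4-bromo-2-methylbut-1-ene | C=C(C)CCBr | starting material |
| 6 | α-iodo ester from conjugate addition (3R) | COC(=O)C(I)[C@H](CCC(C)=C)C#C/C=C/C(C)(C)O | intermediate |
| 7 | acrolein | C=CC=O | starting material |
| 8 | propargyl bromide | C#CCBr | starting material |
| 9 | (±)-hex-1-en-5-yn-3-ol | C=CC(O)CC#C | intermediate |
| 10 | cross-metathesis alcohol | COC(=O)C(I)[C@H](CC/C(C)=C/C(O)CC#C)C#C/C=C/C(C)(C)O | intermediate |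
| 11 | enone | COC(=O)C(I)[C@H](CC/C(C)=C/C(=O)CC#C)C#C/C=C/C(C)(C)O | intermediate |
| 12 | nine-membered-ring enone ester | COC(=O)[C@H]1C(=C)CC(=O)/C=C(\C)CC[C@@H]1C#C/C=C/C(C)(C)O | intermediate |
| 13 | acid | OC(=O)[C@H]1C(=C)CC(=O)/C=C(\C)CC[C@@H]1C#C/C=C/C(C)(C)O | intermediate |
| 14 | iodomethyl ester | ICOC(=O)[C@H]1C(=C)CC(=O)/C=C(\C)CC[C@@H]1C#C/C=C/C(C)(C)O | intermediate |
| 15 | lactone enone | C=C1CC(=O)/C=C(\C)CC[C@@H]2/C(=C\C=C\C(C)(C)O)COC(=O)[C@@H]12 | intermediate |
| 16 | lactone allylic alcohol | C=C1C[C@@H](O)/C=C(\C)CC[C@@H]2/C(=C\C=C\C(C)(C)O)COC(=O)[C@@H]12 | intermediate |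
| 17 | acetoxy-lactone | C=C1C[C@@H](OC(C)=O)/C=C(\C)CC[C@@H]2/C(=C\C=C\C(C)(C)O)COC(=O)[C@@H]12 | intermediate |
| 18 | Asterolaurin D | C=C1C[C@@H](OC(C)=O)/C=C(\C)CC[C@@H]2/C(=C\C=C\C(C)(C)O)CO[C@H](O)[C@@H]12 | target |

**Total steps:** 13. **Longest linear sequence:** 12 (Steps 1, 2, 3, 5–13; Step 4 is a parallel branch).

**Three steps most likely to fail**
1. **Step 7 (9-exo-dig macrocyclisation).** Reduction of the radical by Bu3SnH, other radical modes, strain of the trans ring alkene, or the wrong C1 configuration could all defeat it.
   Fallback: change the ring-closing bond. Install a 2-(bromomethyl)allyl unit on the lactone by Pd-catalysed α-alkenylation, and close the c–d bond by intramolecular CrCl2/NiCl2 allylation of the enal.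
2. **Step 10 (radical lactonisation across an ester).** The required E-ester rotamer is disfavoured, and the radical may instead reduce or attack the exocyclic methylene.
   Fallback: form the pyran by ionic hydroxymethylation of the alkyne (Ni-catalysed reductive coupling with paraformaldehyde and silane) followed by acid lactonisation.
3. **Step 3 (regio- and enantioselective conjugate addition to the dienynoate).** 1,6-addition to give an allene is a competing pathway.
   Fallback: set the C3 centre by Ni/pybox enantioconvergent Negishi coupling of a racemic propargylic bromide with the alkylzinc reagent, then rebuild the ester by homologation.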